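## The problem

The target 27 is a monocyclic bisabolane. One cyclohexanone ring is fused to an oxirane at C2–C3 and joined at C5, through the sp2 carbon C7, to a seven-carbon chain. The numbering used throughout is: C1 carbonyl carbon, C2 the methyl-bearing and C3 the other epoxide carbon, C4 the ring methylene, C5 the ring carbon carrying the side chain, C6 the angelate carbon, C7 the side-chain carbon with the methylene C14, C8 the acetoxy carbon, C9 a methylene, C10=C11 the prenyl alkene.

Five stereocentres must be set, (2S,3S,5S,6S,8S). On the ring, C5 and C6 are trans and the epoxide is cis to the C5 chain. C8 is insulated from the ring by C7 and cannot be controlled from it, so it must arrive with its own reagent-derived configuration. This argues for a convergent union of a C7–C13 piece with a C1–C6 piece at the C5–C7 bond.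

The ring centres can control each other in one useful way. A hydroxyl at C1 on the face of the C5 chain can deliver the epoxide oxygen to that face, and because C1 ends as a ketone this centre is erased afterwards. Nucleophilic epoxidation of the corresponding enone would instead approach anti to the C5 chain.

Several groups will not survive rough treatment. The angelate isomerises to the tiglate under nucleophilic catalysis or base. C6 is an enolisable α-acyloxy ketone carbon. The epoxy ketone is sensitive to base and strong acid. The prenyl and methylene alkenes exclude unselective electrophilic oxidants. The esters and the C1 carbonyl therefore belong at the very end.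

The feature that opens the ring for synthesis is the C2–C3 bond. It is the only ring bond that can be an alkene before the epoxide exists, and no stereocentre has to be created while it is formed. The C1 carbinol that will direct the epoxidation is at the same time an allylic alcohol. A 1,7-diene with an isopropenyl group on C1 and an allyl group on C5 is therefore predisposed to close to exactly the cyclohexenol the endgame needs.

## Retrosynthesis

**C6–O acyl bond (27 ⇒ 24 + 25).** The angelate is the most fragile group, so its ester bond is cut first and 27 is traced to α-hydroxy ketone 24 and angelic acid 25. Cutting the C8 acetate first instead would expose the angelate to two further operations. Compound 24 already holds all five stereocentres. The forward reaction must acylate a hindered α-ketol without nucleophilic catalyst or strong base.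

**C8 acetate and the C6 protecting group (24 ⇒ 23 ⇒ 22 ⇒ 21).** An acetate cannot pass through the organometallic steps, so the C8 oxygen is traced back to the silyl ether of 21. The C6 oxygen is traced to a PMB ether, which chelates magnesium, survives metathesis and oxidation, and leaves under neutral oxidative conditions. The silyl-to-acetyl exchange (21 to 22 to 23) is placed before PMB removal so that only one hydroxyl is ever free. The forward steps must not use base strong enough to enolise C6.

**C1 carbonyl and the epoxide C–O bonds (21 ⇒ 20 ⇒ 19).** The ketone is traced to the alcohol of 20 and the two epoxide C–O bonds are cut to give cyclohexenol 19. This is preferred over cutting to an enone, because the epoxide must lie cis to the C5 chain and only a directing hydroxyl on that face secures this. Compound 19 has two fewer ring stereocentres. The forward epoxidation must choose the ring alkene over the C7 methylene and the prenyl alkene, which a metal-alkoxide-directed oxidant does.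

**Ring bond C2=C3 (19 ⇒ 18).** This is the key cut. Any other ring bond would require a stereocentre to be formed during closure, whereas C2=C3 joins two sp2 carbons between centres that can all be set on an open chain. The precursor 18 is acyclic, with C1, C5, C6 and C8 in place. The forward metathesis must select the isopropenyl group among the other alkenes.

**C1–C2 (18 ⇒ 16 + 17).** The isopropenyl group is removed as Grignard reagent 17, leaving α-alkoxy aldehyde 16. The neighbouring cut C1–C6 would need an acyl-anion equivalent and would break up the C5/C6 pair. One stereocentre and one alkene disappear. The forward addition must be chelation-controlled to give the 1,6-syn relationship, which is what the PMB ether at C6 is for.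

**Oxidation level at C1 and position of the PMB group (16 ⇒ 15 ⇒ 14 ⇒ 13).** Aldehyde 16 comes from primary alcohol 15. The PMB group on O6 of 15 is traced through cyclic acetal 14 to a PMB ether on O1 in 13. The same benzyl unit thus protects the primary oxygen during fragment coupling and ends on C6 without a second protecting group. The forward steps are an oxidative acetal closure and a regioselective reductive opening.

**C5–C7 (13 ⇒ 6 + 11, through 12).** This convergent cut divides the skeleton into epoxide 6 (C1–C6, carrying C5 and C6) and alkenyl bromide 11 (C7–C13, carrying C8), joined through alkenyllithium 12. It is preferred over building the side chain on a ring, because C8 is then fixed independently. The configurations of C5 and C6 come from one epoxide by an invertive opening. Using the ether 6 and not the free alcohol 5 costs one step, but it removes alkoxide-directed attack at C2 and lets induction and bulk steer the nucleophile to C3. The forward reaction must open an internal cis-epoxide with a branched alkenyl nucleophile.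

**Epoxide 6 (6 ⇒ 5 ⇒ 4 ⇒ 3 ⇒ 1 + 2).** The ether bond is cut to epoxy alcohol 5 and the epoxide C–O bonds to Z-allylic alcohol 4. The Z-alkene comes from alkyne 3, and the C3–C4 bond of 3 from propargyl alcohol 1 and allyl bromide 2. The forward sequence needs a semi-reduction that spares the terminal alkene and an asymmetric epoxidation of a cis-allylic alcohol.

**Bromide 11 (11 ⇒ 10 ⇒ 9 ⇒ 7, through 8).** The silyl ether is cut to alcohol 10. The isopropylidene terminus of 10 is cut by a cross-metathesis transform to the allyl compound 9, because direct addition of a prenyl metal would give the branched isomer. The C8–C9 bond of 9 is cut by an asymmetric allylation transform to 2-bromoacrolein 7, through borinate 8. The forward allylation must set C8 by reagent control.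

## Roads not taken

**Alternative 1:** The cut is the C4–C5 ring bond. The cyclohexene is traced to a six-membered lactone A2 from the deoxypentose chiral pool, in which the ring oxygen sits on the later C2, a carbon carrying the methyl and a vinyl group. In the forward key step the silyl ketene acetal of A2 undergoes an Ireland–Claisen rearrangement through a boat-like transition state. The vinyl terminus bonds to the lactone α-carbon, the lactone C–O bond breaks, and the acid A1 results, with the C2–C3 alkene, the C1/C6 acetonide and C7 as a carboxyl group on C5.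

- Merits: ring, trisubstituted alkene and C5 arise in one step with chirality transferred from the pool. The C1 and C6 oxygens are present from the start, and no competing alkene exists.
- Weak points for this target:
  - A1 holds C7 only as a carboxyl carbon. The methylene C14 and the whole C8–C13 chain, including C8, must be built afterwards next to the epimerisable C5, with no handle for C8.
  - The acetonide ties the C1 and C6 oxygens cis, so the C1 oxygen is trans to the side chain. That is the wrong face to direct the epoxide, and the two secondary oxygens must also be told apart.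
  - The quaternary carbinol carbon of A2 must be set with the vinyl group cis to the acetonide.
- Comparison: as a ring construction this road is better, since it sets a stereocentre while closing the ring and raises no chemoselectivity question. The adopted plan sets against this that it reaches the ring with the complete side chain, C8 fixed, and with the C1 and C6 oxygens differentiated and correctly placed. Six steps then remain, where A1 would need considerably more.

**Alternative 2:** The cuts are C1–C2 and C3–C4. Cyclohexenone A3 is traced to the trans-2-silyloxy-3-substituted cyclobutanone A4 and 1-(trimethylsilyl)propyne A5. In the forward key step a zerovalent nickel catalyst, Ni(cod)2 with PCy3, couples the carbonyl of A4 with A5. β-Carbon elimination cleaves C1–C4 and reductive elimination forms C3–C4, expanding the four-membered ring to the enone.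

- Merits: two C–C bonds and the enone are formed in one convergent step. C5 and C6 are carried in from a small ring, and C1 is already at the ketone level.
- Weak points for this target:
  - β-Carbon elimination must break the CH2 bond C1–C4 and not the oxygen-bearing bond C1–C6, and the alkyne must insert with its methyl next to the carbonyl. Both are open questions for an α-silyloxy cyclobutanone, and the C3 silyl group must be removed later.
  - Enantiopure A4 is itself a multistep target and is prone to ring opening and epimerisation.
  - The product is an enone. Its nucleophilic epoxidation would come anti to the C5 substituent, so reduction, directed epoxidation and re-oxidation are needed anyway.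
  - C7 is present only as a ketal-protected methyl ketone. The C8–C13 chain would have to be attached without control of C8.
- Comparison: this road is more convergent in the ring-forming event and better in bond count per step. The adopted plan sets against it a ring closure with only one regiochemical outcome, control of C8 before the fragments meet, and direct delivery of the allylic alcohol needed for the epoxidation.

**Alternative 3:** The cut is the C5–C6 ring bond. The ring is traced to the acyclic (3Z,6Z)-trienal A7, with the C6 aldehyde, a C1 PMB ether and the C5=C7 alkene bearing the C14 methyl. In the forward key step a dialkylaluminium chloride (Me2AlCl) activates the aldehyde of A7. C5 attacks it while a hydrogen of C14 passes to oxygen, giving the trans-cyclohexenol A6 with the C7 methylene, the free C6 hydroxyl and the C2–C3 alkene.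

- Merits: the closure creates the ring, both C5 and C6, the exocyclic alkene and a free C6 hydroxyl ready for angeloylation. That is more than a metathesis does, and the endgame could be a step or two shorter.
- Weak points for this target:
  - A7 needs two trisubstituted Z-alkenes of defined geometry, one flanked by C8. It is also a β,γ-unsaturated α-alkoxy aldehyde, liable to conjugation and epimerisation.
  - The transferred hydrogen can come from C14 or from C8–H, and the Lewis acid can also engage the prenyl alkene or cleave the PMB ether.
  - The facial outcome across C1, C5 and C6 rests on a single transition state, and the relation of C8 to the ring centres is not obviously controlled.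
  - C1 emerges as a PMB ether, so the directing hydroxyl must be unmasked with the angelate already in place.
- Comparison: on paper this is the most step-economical road and its key step builds more. The adopted plan sets against it that each stereocentre comes from a separately precedented, reagent- or chelation-controlled step and that the ring closure has essentially one outcome. The price is a longer linear sequence.

Key step: step 13

Assumption: 2-bromoacrolein 7 and the pinene-derived allylborane of step 5 are used as purchased reagents; 7 polymerises on storage and is distilled just before use.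

## Route

Step 1
Reactants: 1 prop-2-yn-1-ol (propargyl alcohol); 2 3-bromoprop-1-ene (allyl bromide)
Product: 3 hex-5-en-2-yn-1-ol
Conditions: CuI (10 mol%), K2CO3, n-Bu4NCl, DMF, rt
Reagents that add atoms: none
Why: Copper-catalysed allylation of a terminal alkyne: the copper acetylide of 1 displaces bromide from 2, and the weak carbonate base leaves the hydroxyl unalkylated, giving the skipped enyne.

Step 2
Reactants: 3 hex-5-en-2-yn-1-ol
Product: 4 (2Z)-hexa-2,5-dien-1-ol
Conditions: H2 (1 atm), Ni2B (from Ni(OAc)2·4H2O and NaBH4, 10 mol%), ethylenediamine, EtOH, rt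
Reagents that add atoms: none
Why: Alkyne semi-hydrogenation on amine-poisoned nickel boride adds hydrogen syn to the triple bond only, giving the Z-alkene while the terminal alkene is neither reduced nor moved into conjugation.

Step 3
Reactants: 4 (2Z)-hexa-2,5-dien-1-ol
Product: 5 [(2R,3S)-3-(prop-2-en-1-yl)oxiran-2-yl]methanol
Conditions: Ti(OiPr)4 (10 mol%), D-(−)-diisopropyl tartrate (12 mol%), t-BuOOH (in decane), 4 Å molecular sieves, CH2Cl2, −20 °C
Reagents that add atoms: tert-butyl hydroperoxide, CC(C)(C)OO
Why: Sharpless asymmetric epoxidation: the titanium D-(−)-tartrate complex delivers oxygen to the face of the Z-allylic alcohol that gives the (2R,3S) cis-epoxide, and the remote terminal alkene has no directing hydroxyl in reach. Cis-allylic alcohols react more slowly and usually somewhat less selectively than trans ones; material from the minor enantiomer becomes a separable diastereomer after step 8.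

Step 4
Reactants: 5 [(2R,3S)-3-(prop-2-en-1-yl)oxiran-2-yl]methanol
Product: 6 (2R,3S)-2-{[(4-methoxyphenyl)methoxy]methyl}-3-(prop-2-en-1-yl)oxirane
Conditions: NaH, 4-methoxybenzyl bromide, DMF, −20 → 0 °C
Reagents that add atoms: 4-methoxybenzyl bromide, COc1ccc(CBr)cc1
Why: Williamson etherification: with the benzylic bromide already present at low temperature, O-alkylation of the alkoxide should outrun Payne rearrangement. The PMB unit is the one that later ends on O6.

Step 5
Reactants: 7 2-bromoprop-2-enal (2-bromoacrolein)
Product: 9 (3S)-2-bromohexa-1,5-dien-3-ol, via borinate ester 8 (not isolated)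
Conditions: B-allyldiisopinocampheylborane [from (+)-α-pinene], Et2O, −78 °C; then NaOH, H2O2, 0 °C → rt
Reagents that add atoms: B-allyldiisopinocampheylborane [from (+)-α-pinene], C=CCB([C@@H]1C[C@@H]2C[C@H]([C@H]1C)C2(C)C)[C@@H]1C[C@@H]2C[C@H]([C@H]1C)C2(C)C
Why: Brown allylation through a closed chair transition state: the isopinocampheyl groups from (+)-α-pinene direct the allyl group to the aldehyde face that gives the (3S)-carbinol (the later C8). Oxidative work-up cleaves borinate 8 without touching the vinyl bromide.

Step 6
Reactants: 9 (3S)-2-bromohexa-1,5-dien-3-ol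
Product: 10 (3S)-2-bromo-6-methylhepta-1,5-dien-3-ol
Conditions: 2-methylbut-2-ene (large excess), second-generation Grubbs catalyst (H2IMes)(PCy3)Cl2Ru=CHPh (2 mol%), CH2Cl2, rt
Reagents that add atoms: 2-methylbut-2-ene, CC=C(C)C
Why: Olefin cross-metathesis exchanges the terminal methylene of the allyl group for an isopropylidene group. The electron-poor 1,1-disubstituted bromoalkene does not engage the ruthenium alkylidene, and the excess partner suppresses homodimerisation.

Step 7
Reactants: 10 (3S)-2-bromo-6-methylhepta-1,5-dien-3-ol
Product: 11 {[(3S)-2-bromo-6-methylhepta-1,5-dien-3-yl]oxy}(tert-butyl)dimethylsilane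
Conditions: tert-butyldimethylsilyl chloride, imidazole, DMF, rt
Reagents that add atoms: tert-butyldimethylsilyl chloride, CC(C)(C)[Si](C)(C)Cl
Why: Standard imidazole-promoted silylation of a secondary alcohol. The bulky silyl ether tolerates the organolithium, hydride and Grignard steps and resists migration to carbon at −78 °C.

Step 8
Reactants: 11 {[(3S)-2-bromo-6-methylhepta-1,5-dien-3-yl]oxy}(tert-butyl)dimethylsilane; 6 (2R,3S)-2-{[(4-methoxyphenyl)methoxy]methyl}-3-(prop-2-en-1-yl)oxirane
Product: 13 (2S,3S,5S)-5-[(tert-butyldimethylsilyl)oxy]-1-[(4-methoxyphenyl)methoxy]-8-methyl-4-methylidene-3-(prop-2-en-1-yl)non-7-en-2-ol, via alkenyllithium 12 (not isolated)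
Conditions: 11, t-BuLi (2 equiv), Et2O, −78 °C; then 6 and BF3·OEt2, Et2O/THF, −78 °C
Reagents that add atoms: none
Why: Bromine–lithium exchange gives 12, which opens the BF3-activated epoxide by SN2 attack (Lewis-acid-promoted organolithium epoxide opening). Attack should occur at the epoxide carbon distal to the CH2OPMB group, because the ether oxygen retards substitution at the adjacent carbon inductively and sterically. Inversion there sets C5 as S, and the untouched carbinol carbon becomes C6 (S).

Step 9
Reactants: 13 (2S,3S,5S)-5-[(tert-butyldimethylsilyl)oxy]-1-[(4-methoxyphenyl)methoxy]-8-methyl-4-methylidene-3-(prop-2-en-1-yl)non-7-en-2-ol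
Product: 14 (4S)-4-{(4S,6S)-6-[(tert-butyldimethylsilyl)oxy]-9-methyl-5-methylidenedeca-1,8-dien-4-yl}-2-(4-methoxyphenyl)-1,3-dioxolane (both epimers at the acetal carbon)
Conditions: DDQ (1.2 equiv), 4 Å molecular sieves, CH2Cl2, 0 °C
Reagents that add atoms: none
Why: Oxidative acetalisation: under anhydrous conditions DDQ abstracts hydride from the PMB methylene and the neighbouring C6 hydroxyl traps the oxocarbenium ion as the five-membered p-methoxybenzylidene acetal. The acetal epimers converge in step 10.

Step 10
Reactants: 14 (4S)-4-{(4S,6S)-6-[(tert-butyldimethylsilyl)oxy]-9-methyl-5-methylidenedeca-1,8-dien-4-yl}-2-(4-methoxyphenyl)-1,3-dioxolane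
Product: 15 (2S,3S,5S)-5-[(tert-butyldimethylsilyl)oxy]-2-[(4-methoxyphenyl)methoxy]-8-methyl-4-methylidene-3-(prop-2-en-1-yl)non-7-en-1-ol
Conditions: i-Bu2AlH, CH2Cl2, −78 → 0 °C
Reagents that add atoms: none
Why: Regioselective reductive opening of a benzylidene acetal: aluminium binds the less hindered primary oxygen, that C–O bond breaks and hydride reduces the oxocarbenium ion. The PMB group is left on the secondary C6 oxygen and the C1 hydroxyl is freed.

Step 11
Reactants: 15 (2S,3S,5S)-5-[(tert-butyldimethylsilyl)oxy]-2-[(4-methoxyphenyl)methoxy]-8-methyl-4-methylidene-3-(prop-2-en-1-yl)non-7-en-1-ol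
Product: 16 (2S,3S,5S)-5-[(tert-butyldimethylsilyl)oxy]-2-[(4-methoxyphenyl)methoxy]-8-methyl-4-methylidene-3-(prop-2-en-1-yl)non-7-enal
Conditions: Dess–Martin periodinane, NaHCO3, CH2Cl2, 0 °C → rt
Reagents that add atoms: none
Why: Dess–Martin oxidation under buffered, non-basic conditions gives the α-alkoxy aldehyde without epimerising C6. The aldehyde is used at once.

Step 12
Reactants: 16 (2S,3S,5S)-5-[(tert-butyldimethylsilyl)oxy]-2-[(4-methoxyphenyl)methoxy]-8-methyl-4-methylidene-3-(prop-2-en-1-yl)non-7-enal; 17 isopropenylmagnesium bromide (prop-1-en-2-ylmagnesium bromide)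
Product: 18 (3S,4S,5S,7S)-7-[(tert-butyldimethylsilyl)oxy]-4-[(4-methoxyphenyl)methoxy]-2,10-dimethyl-6-methylidene-5-(prop-2-en-1-yl)undeca-1,9-dien-3-ol (the acyclic tetraene: C1 hydroxyl, C6 PMB ether, C5 allyl, C8 TBS ether)
Conditions: MgBr2·OEt2, CH2Cl2, −78 °C; then 17 (THF solution), −78 °C
Reagents that add atoms: none
Why: Chelation-controlled Grignard addition (Cram chelate model): magnesium bridges the aldehyde oxygen and the PMB ether oxygen, and the isopropenyl group attacks from the side of the C6 hydrogen. This should give the 1,6-syn carbinol, C1 (S).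

Step 13
Reactants: 18 (3S,4S,5S,7S)-7-[(tert-butyldimethylsilyl)oxy]-4-[(4-methoxyphenyl)methoxy]-2,10-dimethyl-6-methylidene-5-(prop-2-en-1-yl)undeca-1,9-dien-3-ol
Product: 19 (1S,5S,6S)-5-{(3S)-3-[(tert-butyldimethylsilyl)oxy]-6-methylhepta-1,5-dien-2-yl}-6-[(4-methoxyphenyl)methoxy]-2-methylcyclohex-2-en-1-ol
Conditions: second-generation Grubbs catalyst (H2IMes)(PCy3)Cl2Ru=CHPh (5 mol%), CH2Cl2 (0.005 M), 40 °C
Reagents that add atoms: none
Why: Ring-closing olefin metathesis by the metallacyclobutane mechanism: the ruthenium benzylidene first exchanges onto the only monosubstituted alkene, the allyl terminus at C3. The resulting alkylidene adds [2+2] across the isopropenyl group, and cycloreversion forms the C2=C3 bond with net loss of ethylene. The closest known reaction type is the closure of 1,7-dienes bearing one 1,1-disubstituted terminus to 1-methylcyclohexenes, in particular of 2-methyl-1,7-dien-3-ols to 2-methylcyclohex-2-enols. One ring is closed, the six-membered carbocycle C1–C6, by intramolecular alkylidene–alkene metathesis, and in a ring of this size the new alkene can only be cis. No stereocentre is formed, and C1, C5, C6 and C8 are carried through because no bond to them is made or broken. The selectivity needed is among four alkenes: from the C3 alkylidene the isopropenyl group gives a six-membered ring, the C7 methylene would give a cyclobutene and the prenyl alkene a seven-membered ring. Ring size and the free allylic C1 hydroxyl, which accelerates metathesis at the adjacent alkene, should favour the desired closure. High dilution suppresses intermolecular metathesis of the allyl group.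

Step 14
Reactants: 19 (1S,5S,6S)-5-{(3S)-3-[(tert-butyldimethylsilyl)oxy]-6-methylhepta-1,5-dien-2-yl}-6-[(4-methoxyphenyl)methoxy]-2-methylcyclohex-2-en-1-ol
Product: 20 (1R,2R,3S,4S,6S)-4-{(3S)-3-[(tert-butyldimethylsilyl)oxy]-6-methylhepta-1,5-dien-2-yl}-3-[(4-methoxyphenyl)methoxy]-1-methyl-7-oxabicyclo[4.1.0]heptan-2-ol (epoxide cis to the C1 hydroxyl and to the C5 chain)
Conditions: VO(acac)2 (5 mol%), t-BuOOH (in decane), CH2Cl2, 0 °C → rt
Reagents that add atoms: tert-butyl hydroperoxide, CC(C)(C)OO
Why: Hydroxyl-directed vanadium-catalysed epoxidation: the vanadate ester of the C1 alcohol delivers the peroxide oxygen to the adjacent ring alkene on the face of the hydroxyl, setting C2 and C3 cis to the C5 chain. The C7 methylene (bishomoallylic) and the prenyl alkene have no such delivery and should react far more slowly.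

Step 15
Reactants: 20 (1R,2R,3S,4S,6S)-4-{(3S)-3-[(tert-butyldimethylsilyl)oxy]-6-methylhepta-1,5-dien-2-yl}-3-[(4-methoxyphenyl)methoxy]-1-methyl-7-oxabicyclo[4.1.0]heptan-2-ol
Product: 21 (1S,3S,4S,6S)-4-{(3S)-3-[(tert-butyldimethylsilyl)oxy]-6-methylhepta-1,5-dien-2-yl}-3-[(4-methoxyphenyl)methoxy]-1-methyl-7-oxabicyclo[4.1.0]heptan-2-one
Conditions: Dess–Martin periodinane, NaHCO3, CH2Cl2, rt
Reagents that add atoms: none
Why: Dess–Martin oxidation of the epoxy alcohol to the epoxy ketone under neutral conditions. The C1 centre, having served as the control element, is removed, and the alkenes and the epoxide are untouched.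

Step 16
Reactants: 21 (1S,3S,4S,6S)-4-{(3S)-3-[(tert-butyldimethylsilyl)oxy]-6-methylhepta-1,5-dien-2-yl}-3-[(4-methoxyphenyl)methoxy]-1-methyl-7-oxabicyclo[4.1.0]heptan-2-one
Product: 22 (1S,3S,4S,6S)-4-[(3S)-3-hydroxy-6-methylhepta-1,5-dien-2-yl]-3-[(4-methoxyphenyl)methoxy]-1-methyl-7-oxabicyclo[4.1.0]heptan-2-one
Conditions: HF·pyridine, pyridine, THF, 0 °C → rt
Reagents that add atoms: none
Why: Fluoride-mediated desilylation in a pyridine-buffered medium avoids basic fluoride that could enolise C6, and is mild enough to leave the epoxy ketone and the PMB ether intact.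

Step 17
Reactants: 22 (1S,3S,4S,6S)-4-[(3S)-3-hydroxy-6-methylhepta-1,5-dien-2-yl]-3-[(4-methoxyphenyl)methoxy]-1-methyl-7-oxabicyclo[4.1.0]heptan-2-one
Product: 23 (1S,3S,4S,6S)-4-[(3S)-3-(acetyloxy)-6-methylhepta-1,5-dien-2-yl]-3-[(4-methoxyphenyl)methoxy]-1-methyl-7-oxabicyclo[4.1.0]heptan-2-one
Conditions: Ac2O, pyridine, DMAP (cat.), CH2Cl2, 0 °C → rt
Reagents that add atoms: acetic anhydride, CC(=O)OC(C)=O
Why: Standard acylation of the only free hydroxyl, the allylic C8 alcohol, with retention at C8.

Step 18
Reactants: 23 (1S,3S,4S,6S)-4-[(3S)-3-(acetyloxy)-6-methylhepta-1,5-dien-2-yl]-3-[(4-methoxyphenyl)methoxy]-1-methyl-7-oxabicyclo[4.1.0]heptan-2-one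
Product: 24 (1S,3S,4S,6S)-4-[(3S)-3-(acetyloxy)-6-methylhepta-1,5-dien-2-yl]-3-hydroxy-1-methyl-7-oxabicyclo[4.1.0]heptan-2-one
Conditions: DDQ, CH2Cl2/pH 7 phosphate buffer, 0 °C → rt
Reagents that add atoms: none
Why: Oxidative PMB cleavage: DDQ oxidises the electron-rich benzyl ether to an oxocarbenium ion that water hydrolyses, freeing the C6 hydroxyl under neutral conditions that the acetate, the epoxy ketone and the isolated alkenes tolerate.

Step 19
Reactants: 24 (1S,3S,4S,6S)-4-[(3S)-3-(acetyloxy)-6-methylhepta-1,5-dien-2-yl]-3-hydroxy-1-methyl-7-oxabicyclo[4.1.0]heptan-2-one; 25 (2Z)-2-methylbut-2-enoic acid (angelic acid)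
Product: 27 (1S,3S,4S,6S)-4-[(3S)-3-(acetyloxy)-6-methylhepta-1,5-dien-2-yl]-1-methyl-2-oxo-7-oxabicyclo[4.1.0]heptan-3-yl (2Z)-2-methylbut-2-enoate (CNP0125636.1), via mixed anhydride 26 (not isolated)
Conditions: 25, 2,4,6-trichlorobenzoyl chloride, Et3N, toluene, rt; then 24, 75 °C
Reagents that add atoms: none
Why: Yamaguchi-type mixed-anhydride esterification without a nucleophilic catalyst: the alcohol attacks the less hindered angeloyl carbonyl of 26. Leaving out DMAP and strong base avoids the conjugate addition–elimination that converts angelates into tiglates and limits enolisation at C6.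

## Compound list

1 | prop-2-yn-1-ol (propargyl alcohol) | C#CCO | starting material
2 | 3-bromoprop-1-ene (allyl bromide) | C=CCBr | starting material
3 | hex-5-en-2-yn-1-ol | C=CCC#CCO | intermediate
4 | (2Z)-hexa-2,5-dien-1-ol | OC/C=C\CC=C | intermediate
5 | [(2R,3S)-3-(prop-2-en-1-yl)oxiran-2-yl]methanol | OC[C@H]1O[C@H]1CC=C | intermediate
6 | (2R,3S)-2-{[(4-methoxyphenyl)methoxy]methyl}-3-(prop-2-en-1-yl)oxirane | COc1ccc(COC[C@H]2O[C@H]2CC=C)cc1 | intermediate
7 | 2-bromoprop-2-enal (2-bromoacrolein) | C=C(Br)C=O | starting material
8 | (3S)-2-bromohexa-1,5-dien-3-yl diisopinocampheylborinate | C=C(Br)[C@H](CC=C)OB([C@@H]1C[C@@H]2C[C@H]([C@H]1C)C2(C)C)[C@@H]1C[C@@H]2C[C@H]([C@H]1C)C2(C)C | intermediate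
9 | (3S)-2-bromohexa-1,5-dien-3-ol | C=C(Br)[C@H](CC=C)O | intermediate
10 | (3S)-2-bromo-6-methylhepta-1,5-dien-3-ol | C=C(Br)[C@H](CC=C(C)C)O | intermediate
11 | {[(3S)-2-bromo-6-methylhepta-1,5-dien-3-yl]oxy}(tert-butyl)dimethylsilane | C=C(Br)[C@H](CC=C(C)C)O[Si](C)(C)C(C)(C)C | intermediate
12 | {(3S)-3-[(tert-butyldimethylsilyl)oxy]-6-methylhepta-1,5-dien-2-yl}lithium | [Li]C(=C)[C@H](CC=C(C)C)O[Si](C)(C)C(C)(C)C | intermediate
13 | (2S,3S,5S)-5-[(tert-butyldimethylsilyl)oxy]-1-[(4-methoxyphenyl)methoxy]-8-methyl-4-methylidene-3-(prop-2-en-1-yl)non-7-en-2-ol | C=C([C@H](CC=C(C)C)O[Si](C)(C)C(C)(C)C)[C@H](CC=C)[C@H](O)COCc1ccc(OC)cc1 | intermediate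
14 | (4S)-4-{(4S,6S)-6-[(tert-butyldimethylsilyl)oxy]-9-methyl-5-methylidenedeca-1,8-dien-4-yl}-2-(4-methoxyphenyl)-1,3-dioxolane (both acetal epimers) | C=C([C@H](CC=C(C)C)O[Si](C)(C)C(C)(C)C)[C@H](CC=C)[C@H]1COC(c2ccc(OC)cc2)O1 | intermediate
15 | (2S,3S,5S)-5-[(tert-butyldimethylsilyl)oxy]-2-[(4-methoxyphenyl)methoxy]-8-methyl-4-methylidene-3-(prop-2-en-1-yl)non-7-en-1-ol | C=C([C@H](CC=C(C)C)O[Si](C)(C)C(C)(C)C)[C@H](CC=C)[C@H](OCc1ccc(OC)cc1)CO | intermediate
16 | (2S,3S,5S)-5-[(tert-butyldimethylsilyl)oxy]-2-[(4-methoxyphenyl)methoxy]-8-methyl-4-methylidene-3-(prop-2-en-1-yl)non-7-enal | C=C([C@H](CC=C(C)C)O[Si](C)(C)C(C)(C)C)[C@H](CC=C)[C@H](OCc1ccc(OC)cc1)C=O | intermediate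
17 | isopropenylmagnesium bromide (prop-1-en-2-ylmagnesium bromide) | CC(=C)[Mg]Br | starting material
18 | (3S,4S,5S,7S)-7-[(tert-butyldimethylsilyl)oxy]-4-[(4-methoxyphenyl)methoxy]-2,10-dimethyl-6-methylidene-5-(prop-2-en-1-yl)undeca-1,9-dien-3-ol | C=C([C@H](CC=C(C)C)O[Si](C)(C)C(C)(C)C)[C@H](CC=C)[C@H](OCc1ccc(OC)cc1)[C@@H](O)C(C)=C | intermediate
19 | (1S,5S,6S)-5-{(3S)-3-[(tert-butyldimethylsilyl)oxy]-6-methylhepta-1,5-dien-2-yl}-6-[(4-methoxyphenyl)methoxy]-2-methylcyclohex-2-en-1-ol | C=C([C@H](CC=C(C)C)O[Si](C)(C)C(C)(C)C)[C@@H]1CC=C(C)[C@H](O)[C@H]1OCc1ccc(OC)cc1 | intermediate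
20 | (1R,2R,3S,4S,6S)-4-{(3S)-3-[(tert-butyldimethylsilyl)oxy]-6-methylhepta-1,5-dien-2-yl}-3-[(4-methoxyphenyl)methoxy]-1-methyl-7-oxabicyclo[4.1.0]heptan-2-ol | C=C([C@H](CC=C(C)C)O[Si](C)(C)C(C)(C)C)[C@@H]1C[C@@H]2O[C@]2(C)[C@H](O)[C@H]1OCc1ccc(OC)cc1 | intermediate
21 | (1S,3S,4S,6S)-4-{(3S)-3-[(tert-butyldimethylsilyl)oxy]-6-methylhepta-1,5-dien-2-yl}-3-[(4-methoxyphenyl)methoxy]-1-methyl-7-oxabicyclo[4.1.0]heptan-2-one | C=C([C@H](CC=C(C)C)O[Si](C)(C)C(C)(C)C)[C@@H]1C[C@@H]2O[C@]2(C)C(=O)[C@H]1OCc1ccc(OC)cc1 | intermediate
22 | (1S,3S,4S,6S)-4-[(3S)-3-hydroxy-6-methylhepta-1,5-dien-2-yl]-3-[(4-methoxyphenyl)methoxy]-1-methyl-7-oxabicyclo[4.1.0]heptan-2-one | C=C([C@H](CC=C(C)C)O)[C@@H]1C[C@@H]2O[C@]2(C)C(=O)[C@H]1OCc1ccc(OC)cc1 | intermediate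
23 | (1S,3S,4S,6S)-4-[(3S)-3-(acetyloxy)-6-methylhepta-1,5-dien-2-yl]-3-[(4-methoxyphenyl)methoxy]-1-methyl-7-oxabicyclo[4.1.0]heptan-2-one | C=C([C@H](CC=C(C)C)OC(C)=O)[C@@H]1C[C@@H]2O[C@]2(C)C(=O)[C@H]1OCc1ccc(OC)cc1 | intermediate
24 | (1S,3S,4S,6S)-4-[(3S)-3-(acetyloxy)-6-methylhepta-1,5-dien-2-yl]-3-hydroxy-1-methyl-7-oxabicyclo[4.1.0]heptan-2-one | C=C([C@H](CC=C(C)C)OC(C)=O)[C@@H]1C[C@@H]2O[C@]2(C)C(=O)[C@H]1O | intermediate
25 | (2Z)-2-methylbut-2-enoic acid (angelic acid) | C/C=C(/C)C(O)=O | starting material
26 | (2Z)-2-methylbut-2-enoic 2,4,6-trichlorobenzoic anhydride | C/C=C(/C)C(=O)OC(=O)c1c(Cl)cc(Cl)cc1Cl | intermediate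
27 | (1S,3S,4S,6S)-4-[(3S)-3-(acetyloxy)-6-methylhepta-1,5-dien-2-yl]-1-methyl-2-oxo-7-oxabicyclo[4.1.0]heptan-3-yl (2Z)-2-methylbut-2-enoate (CNP0125636.1) | C=C([C@H](CC=C(C)C)OC(C)=O)[C@@H]1C[C@@H]2O[C@]2(C)C(=O)[C@H]1OC(=O)/C(C)=C\C | target

## Step count and least certain steps

Total: 19 steps. Longest linear sequence: 16 steps (steps 1–4 and 8–19, from 1). The bromide branch (steps 5–7) joins at step 8.

**Step 13 (key step).** The most likely failure is loss of ring-size selectivity. Once loaded on the allyl group, the alkylidene can also reach the trisubstituted C10=C11 alkene and close a seven-membered ring with loss of the isopropylidene terminus. If closure onto the hindered isopropenyl group is slow, intermolecular metathesis of the allyl termini takes over. Both become likelier because the chain next to the reacting centres is bulky.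

The fallback keeps the C2–C3 closure but makes it between two monosubstituted alkenes and adds the C2 methyl afterwards. It sets out from aldehyde 16 and returns at cyclohexenol 19. Chelation-controlled addition of vinylmagnesium bromide (CH2=CHMgBr, MgBr2·OEt2, CH2Cl2, −78 °C) would give the vinyl carbinol F1. Ring-closing metathesis of its two terminal alkenes with the same catalyst, far faster than any reaction of the trisubstituted alkene, would give the cyclohexenol F2. Dess–Martin oxidation would give the enone F3, and iodine with pyridine the 2-iodoenone F4. Stille methylation (Me4Sn, Pd2(dba)3, AsPh3, CuI) would give the 2-methylenone F5. Luche reduction (NaBH4, CeCl3·7H2O, MeOH, −78 °C) delivers hydride axially to the half-chair that keeps the C5 and C6 substituents equatorial, and should return the C1 alcohol trans to the C6 ether, that is 19.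

**Step 8.** The most likely failure is slow attack of the branched, α-oxygenated alkenyllithium on an internal cis-epoxide. Lewis-acid-induced rearrangement of the epoxide, attack at the carbon next to the ether, or migration of silicon from oxygen to the lithiated carbon of 12 could then compete.

The fallback changes substrate, metal and the source of regiocontrol. It sets out from the unprotected epoxy alcohol 5 (with 12) and returns at acetal 14. Transmetalation of 12 with Et2AlCl would give the alkenyl(diethyl)alane F6. F6 is allowed to react with the lithium alkoxide of 5 (from 5 and n-BuLi) in toluene/hexane. The aluminium alkoxide formed at O1 activates the epoxide from within, and a second molecule of alane delivers the alkenyl group to C3 with inversion, giving the 1,2-diol F7. F7 with 4-methoxybenzaldehyde dimethyl acetal and pyridinium p-toluenesulfonate gives 14.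

**Step 12.** The most likely failure is poor facial selectivity. THF from the Grignard solution competes with the PMB oxygen for magnesium, and the branched C5 substituent may favour the non-chelated Felkin–Anh mode, which leads to the 1,6-anti carbinol.

The fallback sets C1 by reagent-controlled reduction instead of addition. It sets out from aldehyde 16 and returns at 18. The addition of 17 is run without regard to selectivity. The carbinol mixture is oxidised with Dess–Martin periodinane to the isopropenyl ketone F8. F8 is reduced with (S)-2-methyl-CBS-oxazaborolidine and catecholborane in toluene at −78 °C. With the alkenyl group acting as the larger ketone substituent, the reagent is expected to give the (S)-carbinol. This is also the Felkin–Anh product of a non-chelating hydride, so reagent and substrate should reinforce each other and give 18.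

**Step 19.** The most likely failures are partial Z-to-E isomerisation of the angeloyl unit during activation and heating, and amine-induced enolisation at C6 of the α-ketol (epimerisation or transposition of the carbonyl) at 75 °C.

The fallback builds the Z-alkene on the ester instead of acylating with the preformed acid. It sets out from 24 and returns at 27. Esterification of 24 with 2-[bis(2,2,2-trifluoroethoxy)phosphoryl]propanoic acid (N,N'-dicyclohexylcarbodiimide, CH2Cl2, 0 °C) would give the phosphonopropanoate F9. Still–Gennari olefination of F9 with acetaldehyde (KN(SiMe3)2, 18-crown-6, THF, −78 °C) should give the Z-configured 2-methylbut-2-enoate 27. The phosphonate is deprotonated in preference to the ketone at this temperature.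

## Further compounds

F1 | step 13 | (3S,4S,5S,7S)-7-[(tert-butyldimethylsilyl)oxy]-4-[(4-methoxyphenyl)methoxy]-10-methyl-6-methylidene-5-(prop-2-en-1-yl)undeca-1,9-dien-3-ol | C=C([C@H](CC=C(C)C)O[Si](C)(C)C(C)(C)C)[C@H](CC=C)[C@H](OCc1ccc(OC)cc1)[C@@H](O)C=C
F2 | step 13 | (1S,5S,6S)-5-{(3S)-3-[(tert-butyldimethylsilyl)oxy]-6-methylhepta-1,5-dien-2-yl}-6-[(4-methoxyphenyl)methoxy]cyclohex-2-en-1-ol | C=C([C@H](CC=C(C)C)O[Si](C)(C)C(C)(C)C)[C@@H]1CC=C[C@H](O)[C@H]1OCc1ccc(OC)cc1
F3 | step 13 | (5S,6S)-5-{(3S)-3-[(tert-butyldimethylsilyl)oxy]-6-methylhepta-1,5-dien-2-yl}-6-[(4-methoxyphenyl)methoxy]cyclohex-2-en-1-one | C=C([C@H](CC=C(C)C)O[Si](C)(C)C(C)(C)C)[C@@H]1CC=CC(=O)[C@H]1OCc1ccc(OC)cc1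
F4 | step 13 | (5S,6S)-5-{(3S)-3-[(tert-butyldimethylsilyl)oxy]-6-methylhepta-1,5-dien-2-yl}-2-iodo-6-[(4-methoxyphenyl)methoxy]cyclohex-2-en-1-one | C=C([C@H](CC=C(C)C)O[Si](C)(C)C(C)(C)C)[C@@H]1CC=C(I)C(=O)[C@H]1OCc1ccc(OC)cc1
F5 | step 13 | (5S,6S)-5-{(3S)-3-[(tert-butyldimethylsilyl)oxy]-6-methylhepta-1,5-dien-2-yl}-6-[(4-methoxyphenyl)methoxy]-2-methylcyclohex-2-en-1-one | C=C([C@H](CC=C(C)C)O[Si](C)(C)C(C)(C)C)[C@@H]1CC=C(C)C(=O)[C@H]1OCc1ccc(OC)cc1
F6 | step 8 | {(3S)-3-[(tert-butyldimethylsilyl)oxy]-6-methylhepta-1,5-dien-2-yl}(diethyl)alane | CC[Al](CC)C(=C)[C@H](CC=C(C)C)O[Si](C)(C)C(C)(C)C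
F7 | step 8 | (2S,3S,5S)-5-[(tert-butyldimethylsilyl)oxy]-8-methyl-4-methylidene-3-(prop-2-en-1-yl)non-7-ene-1,2-diol | C=C([C@H](CC=C(C)C)O[Si](C)(C)C(C)(C)C)[C@H](CC=C)[C@H](O)CO
F8 | step 12 | (4S,5S,7S)-7-[(tert-butyldimethylsilyl)oxy]-4-[(4-methoxyphenyl)methoxy]-2,10-dimethyl-6-methylidene-5-(prop-2-en-1-yl)undeca-1,9-dien-3-one | C=C([C@H](CC=C(C)C)O[Si](C)(C)C(C)(C)C)[C@H](CC=C)[C@H](OCc1ccc(OC)cc1)C(=O)C(C)=C
F9 | step 19 | (1S,3S,4S,6S)-4-[(3S)-3-(acetyloxy)-6-methylhepta-1,5-dien-2-yl]-1-methyl-2-oxo-7-oxabicyclo[4.1.0]heptan-3-yl 2-[bis(2,2,2-trifluoroethoxy)phosphoryl]propanoate | C=C([C@H](CC=C(C)C)OC(C)=O)[C@@H]1C[C@@H]2O[C@]2(C)C(=O)[C@H]1OC(=O)C(C)P(=O)(OCC(F)(F)F)OCC(F)(F)F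
A1 | alternative 1 | cyclohexene carboxylic acid with the C1/C6 acetonide, the C2–C3 alkene and the C7 carboxyl on C5 | OC(=O)[C@@H]1CC=C(C)[C@H]2OC(C)(C)O[C@H]21
A2 | alternative 1 | six-membered lactone with the C1/C6 acetonide and a methyl- and vinyl-substituted carbon at the ring oxygen | C=C[C@]1(C)OC(=O)C[C@@H]2OC(C)(C)O[C@@H]21
A3 | alternative 2 | 6-[(tert-butyldimethylsilyl)oxy]-2-methyl-5-(2-methyl-1,3-dioxolan-2-yl)-3-(trimethylsilyl)cyclohex-2-en-1-one | CC1=C([Si](C)(C)C)C[C@@H](C2(C)OCCO2)[C@H](O[Si](C)(C)C(C)(C)C)C1=O
A4 | alternative 2 | trans-2-[(tert-butyldimethylsilyl)oxy]-3-(2-methyl-1,3-dioxolan-2-yl)cyclobutan-1-one | O=C1C[C@@H](C2(C)OCCO2)[C@@H]1O[Si](C)(C)C(C)(C)C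
A5 | alternative 2 | 1-(trimethylsilyl)propyne | CC#C[Si](C)(C)C
A6 | alternative 3 | trans-cyclohexenol with the C7 methylene, the C1 PMB ether, the free C6 hydroxyl and the C2–C3 alkene | C=C([C@H](CC=C(C)C)O[Si](C)(C)C(C)(C)C)[C@@H]1CC=C(C)[C@H](OCc2ccc(OC)cc2)[C@H]1O
A7 | alternative 3 | acyclic (3Z,6Z)-trienal with the C6 aldehyde, the C1 PMB ether and the C8 silyl ether | O=C[C@@H](OCc1ccc(OC)cc1)/C(C)=C\C/C=C(/C)[C@H](CC=C(C)C)O[Si](C)(C)C(C)(C)C
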